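The first nucleophile is charged at 0.700 equiv against the starting material and competes with solvolysis, so I ask one thing of the earlier runs: at what level of first nucleophile, as a fraction of the charge, do solvolysis product and target form equally fast?

| setting | east | north-east | south-east | winter | midnight | autumn | dusk | summer |
|---|---|---|---|---|---|---|---|---|
| starting material | 14 mM | 7 mM | 28 mM | 14 mM (fed, over 5.0 h) | 14 mM | 14 mM (fed, over 5.0 h) | 14 mM | 14 mM |
| first nucleophile | 0.70 equiv | 0.70 equiv | 0.70 equiv | 0.700 equiv | 0.700 equiv (in portions, 5, over 5.0 h) | 0.700 equiv | 0.700 equiv (fed, over 80 min) | 0.700 equiv |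
| second nucleophile | 5 equiv | 5 equiv | 5 equiv | 5.00 equiv | 5.00 equiv | 5.00 equiv | 5.00 equiv | 5.00 equiv |
| temperature | 75 °C | 86 °C | 75 °C |  | 80 °C | 80 °C | 80 °C | 80 °C |
| remark | run made earlier | run made earlier | run made earlier | the addition at 60 °C, then warmed to 80 °C; the feed brings no volume worth counting | first portion at the start, last at 5.0 h | all else is in the flask from the start; the feed brings no volume worth counting | all else is in the flask from the start; the feed brings no volume worth counting | everything together at the start |
| time |  |  |  | 8.0 h | 8.0 h | 8.0 h | 8.0 h | 8.0 h |

| run | time / h | solvolysis product / % | target / % |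
|---|---|---|---|
| east | 1.33 | 4 | 10 |
| east | 2.50 | 9 | 17 |
| east | 4.00 | 14 | 28 |
| east | 5.00 | 17 | 30 |
| east | 6.00 | 18 | 30 |
| east | 8.00 | 20 | 32 |
| north-east | 0.417 | 9 | 7 |
| north-east | 0.667 | 14 | 11 |
| north-east | 1.00 | 22 | 14 |
| north-east | 2.00 | 35 | 23 |
| north-east | 3.00 | 40 | 23 |
| north-east | 5.00 | 45 | 19 |
| south-east | 0.833 | 1 | 9 |
| south-east | 1.50 | 7 | 16 |
| south-east | 2.50 | 5 | 23 |
| south-east | 3.00 | 7 | 24 |
| south-east | 4.00 | 7 | 29 |
| south-east | 5.00 | 9 | 32 |

(each reading ± 1.5 percentage points)

- the analysis behind the earlier runs scatters by 1.5 percentage points, standard deviation

* which flask leads in amount of solvolysis product, in percent of the starting material charged ("all alike" within 1.5 percentage points) (winter / midnight / autumn / dusk / summer / all alike)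
* how much solvolysis product is there at the end, in percent of the starting material charged: winter
* how much solvolysis product is there at the end, in percent of the starting material charged: midnight
* how much solvolysis product is there at the end, in percent of the starting material charged: autumn
* how much solvolysis product is there at the end, in percent of the starting material charged: dusk
* how much solvolysis product is there at the end, in percent of the starting material charged: summer

I call that level the break-even level β, a selectivity factor written as an amount. If each unit of nucleophile used brings β divided by the level left of solvolysis product, the curve is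

solvolysis product = β × ln(nucleophile charged / nucleophile left)

Counting the target as the nucleophile used, the east run at 5.00 h reads

β = 0.304

The south-east run at 5.00 h reads 0.147. Its charge is twice the east charge, so on the east charge this is 0.295, a match within the scatter. The north-east run at 0.667 h, at 86 °C, reads 0.409 on the same charge. Between 75 °C and 86 °C I take the geometric mean for 80 °C:

β = 0.353

Now I draw the summer curve. It starts at a slope of 0.504 of solvolysis product per unit of nucleophile used. It crosses slope one when the level reaches β, with 24.2% of solvolysis product made, and past that point solvolysis product forms faster than target.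

The midnight flask starts beyond the crossing, since its first portion of 0.140 is below β, with a slope of 2.52. The dusk flask starts from an empty level, so the start does not separate those two, and I compare how long each level is held below β: the first nucleophile charged so far passes β at 2.50 h in midnight but at 0.672 h in dusk, and the level cannot stand above what has been charged. On that comparison I put midnight at the head, and I reckon no end values of my own.

The forecast names midnight, with winter 16%, midnight 35%, autumn 21%, dusk 29% and summer 26%. Its ground is “Starving the nucleophile (portions) maximises solvolysis”.

The flasks give midnight at the head, with winter 17.7%, midnight 35.8%, autumn 23.5%, dusk 29.6% and summer 27.0%.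

    target → over-reaction product (k = 0.0839 h⁻¹, Ea = 113 kJ mol⁻¹)
    starting material + intermediate → side product A (k = 3.47 M⁻¹ h⁻¹, Ea = 74.0 kJ mol⁻¹)
    intermediate → solvolysis product (k = 3.86 h⁻¹, Ea = 109 kJ mol⁻¹)
    starting material → intermediate (k = 0.364 h⁻¹, Ea = 115 kJ mol⁻¹)
    second nucleophile + intermediate → other capture product (k = 49.2 M⁻¹ h⁻¹, Ea = 86.0 kJ mol⁻¹)
    first nucleophile + intermediate → target (k = 969 M⁻¹ h⁻¹, Ea = 74.0 kJ mol⁻¹)
    intermediate → side product B (k = 0.0893 h⁻¹, Ea = 129 kJ mol⁻¹)
    (constants at 80 °C)

In winter at 5.93 h the intermediate passes into target 1.8 times as fast as into solvolysis product, and with 52% of its first nucleophile left at the end, the curve gives winter a β of 0.269 against the 0.353 I carried. The neighbour of winter with 35 mM of starting material ends at 8.89% of solvolysis product with 44% of its first nucleophile left, which on the winter charge is a β of 0.270.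

Readings and results come from a simulation with constants of no real substance, and the scatter is random.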